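**Strategy.** Ring A of the labdane decalin (C1–C5 and C10, labdane numbering) is opened at C1–C2 and C3–C4, which excises the C2–C3 ethano bridge as vinyltriphenylphosphonium bromide. The key step exploits two features: C4 is α to the C19 ester, hence an enolate donor, and C1 hangs on quaternary C10, hence a non-enolisable aldehyde acceptor. Michael addition of the C4 ester enolate to the vinylphosphonium salt and intramolecular Wittig closure of the resulting C2 ylide onto the C1 aldehyde assemble ring A in one flask. The precursor is a monocyclic ring B aldehyde ester carrying C5, C9 and C10; C4 methylation, C8 methylenation and side-chain olefination follow.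

Key step: step 8

Remark: labdane numbering (C17 on C8, C18/C19 on C4, C20 on C10) labels all atoms; C9 is formed without control in step 5, so the SMILES of 10–20 leave it open, and it is set by equilibration in step 11.

Step 1
Reactants: 1 2-methylcyclohex-2-en-1-one
Product: 2 (S)-2-methylcyclohex-2-en-1-ol
Conditions: (R)-Me-CBS oxazaborolidine (cat.), catecholborane, toluene, −78 °C
Reagents that add atoms: none
Why: Corey–Bakshi–Shibata reduction, in which the catalyst-bound borane should deliver hydride to one carbonyl face with the alkenyl branch acting as the large group, setting the (S) carbinol centre (future C9) whose chirality is relayed to C5 in step 2.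

Step 2
Reactants: 2 (S)-2-methylcyclohex-2-en-1-ol; 3 trimethyl orthoacetate
Product: 6 methyl 2-[(1S)-2-methylcyclohex-2-en-1-yl]acetate, via mixed orthoester 4 (not isolated), via ketene acetal 5 (not isolated)
Conditions: propionic acid (cat.), o-xylene, 140 °C (sealed tube)
Reagents that add atoms: none
Why: Johnson–Claisen rearrangement, whose suprafacial [3,3] shift forms the C5–C4 bond on the ring face that the C–O bond leaves, so the carbinol chirality is transferred to C5 (S) and the alkene moves to C9=C10.

Step 3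
Reactants: 6 methyl 2-[(1S)-2-methylcyclohex-2-en-1-yl]acetate
Product: 7 methyl 2-[(1S)-2-methyl-4-oxocyclohex-2-en-1-yl]acetate
Conditions: Rh2(C6H10NO)4 (dirhodium tetracaprolactamate, cat.), t-BuOOH, K2CO3, CH2Cl2, rt
Reagents that add atoms: tert-butyl hydroperoxide CC(C)(C)OO
Why: Allylic C–H oxidation to the enone should occur at the secondary allylic C8 methylene next to the alkene CH, as in the oxidation of Δ5-steroids to 7-ketones, while the tertiary C5–H cannot give a ketone and the C5 stereocentre is untouched.

Step 4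
Reactants: 7 methyl 2-[(1S)-2-methyl-4-oxocyclohex-2-en-1-yl]acetate
Product: 8 methyl 2-[(1S,2S)-2-ethenyl-2-methyl-4-(trimethylsilyloxy)cyclohex-3-en-1-yl]acetate
Conditions: CH2=CHMgBr, CuBr·SMe2 (cat.), TMSCl, HMPA, THF, −78 °C; Et3N, non-aqueous work-up
Reagents that add atoms: vinylmagnesium bromide C=C[Mg]Br; chlorotrimethylsilane C[Si](C)(C)Cl
Why: Copper-catalysed conjugate addition with silyl trapping, in which allylic 1,2-strain with the C10 methyl should hold the C5 side chain pseudo-axial so that vinyl adds to C10 anti to it (quaternary C10, vinyl trans to the acetate arm) and the enolate is fixed as the C8–C9 silyl enol ether.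

Step 5
Reactants: 8 methyl 2-[(1S,2S)-2-ethenyl-2-methyl-4-(trimethylsilyloxy)cyclohex-3-en-1-yl]acetate; 9 but-3-en-2-one
Product: 10 methyl 2-[(1S,2S,3RS)-2-ethenyl-2-methyl-4-oxo-3-(3-oxobutyl)cyclohexyl]acetate
Conditions: TiCl4, CH2Cl2, −78 °C; aq. NaHCO3
Reagents that add atoms: none
Why: Mukaiyama–Michael addition, in which the regiodefined enol ether can react only at C9; the C9 configuration is not controlled here and is corrected next to the C8 ketone in step 11.

Step 6
Reactants: 10 methyl 2-[(1S,2S,3RS)-2-ethenyl-2-methyl-4-oxo-3-(3-oxobutyl)cyclohexyl]acetate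
Product: 11 methyl 2-[(6RS,7S,8S)-7-ethenyl-7-methyl-6-[2-(2-methyl-1,3-dioxolan-2-yl)ethyl]-1,4-dioxaspiro[4.5]decan-8-yl]acetate
Conditions: (TMSOCH2)2, TMSOTf (cat.), CH2Cl2, −78 to −20 °C; pyridine
Reagents that add atoms: 1,2-bis(trimethylsilyloxy)ethane C[Si](C)(C)OCCO[Si](C)(C)C
Why: Silyl-transfer ketalisation of both ketones under aprotic conditions should leave the methyl ester intact and make C4–H2 the only acidic C–H for step 8; no stereocentre is formed.

Step 7
Reactants: 11 methyl 2-[(6RS,7S,8S)-7-ethenyl-7-methyl-6-[2-(2-methyl-1,3-dioxolan-2-yl)ethyl]-1,4-dioxaspiro[4.5]decan-8-yl]acetate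
Product: 13 methyl 2-[(6RS,7S,8S)-7-formyl-7-methyl-6-[2-(2-methyl-1,3-dioxolan-2-yl)ethyl]-1,4-dioxaspiro[4.5]decan-8-yl]acetate, via ozonide 12 (not isolated)
Conditions: O3, CH2Cl2, −78 °C; then Me2S, −78 °C to rt
Reagents that add atoms: ozone [O-][O+]=O
Why: Ozonolysis with reductive work-up cleaves the only alkene to the C1 aldehyde, which sits on quaternary C10 and therefore can neither enolise nor epimerise.

Step 8
Reactants: 13 methyl 2-[(6RS,7S,8S)-7-formyl-7-methyl-6-[2-(2-methyl-1,3-dioxolan-2-yl)ethyl]-1,4-dioxaspiro[4.5]decan-8-yl]acetate; 14 vinyltriphenylphosphonium bromide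
Product: 17 methyl 8,8:13,13-bis(ethylenedioxy)-14,15,17,18-tetranorlabd-1-en-19-oate (5α-H, 10β-methyl; C4/C9 epimers), via lithium ester enolate 15 (not isolated), via phosphonium ylide 16 (not isolated)
Conditions: LiTMP (lithium 2,2,6,6-tetramethylpiperidide, from the amine and n-BuLi), THF, −78 °C; then 14, −78 °C to rt, then 50 °C
Reagents that add atoms: none
Why: LiTMP removes a C4 proton α to the C19 ester, the only acidic C–H in 13, and the enolate 15 adds through C4 to the β-carbon of the vinylphosphonium salt (C3–C4 bond), which turns C2 into a non-stabilised ylide 16; the ylide attacks the C1 aldehyde intramolecularly and the oxaphosphetane collapses to the cis C1=C2 bond of ring A and Ph3PO (C1–C2 bond). The closest known reaction type is the Schweizer-type annulation, a tandem Michael addition–intramolecular Wittig reaction of enolates with vinylphosphonium salts. Ring A is closed in the second event by 6-exo-trig addition of the C2 ylide carbon to the C1 carbonyl, the first bond being formed intermolecularly. The only new stereocentre is C4 (CH), which may form as either epimer without consequence because it is planarised again in step 10, whereas C5, C9 and C10 cannot epimerise under the conditions. The step needs ester deprotonation in the presence of an aldehyde; this should be secured by the aldehyde being non-enolisable and buried on quaternary C10 between two substituted ring carbons, by a bulky amide base that cannot transfer hydride, and by the reversibility of any aldol addition (the intramolecular one would give a strained cyclobutanol), which leaves the six-membered Wittig closure as the only irreversible exit.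

Step 9
Reactants: 17 methyl 8,8:13,13-bis(ethylenedioxy)-14,15,17,18-tetranorlabd-1-en-19-oate
Product: 18 methyl 8,8:13,13-bis(ethylenedioxy)-14,15,17,18-tetranorlabdan-19-oate (C4/C9 epimers)
Conditions: H2 (1 atm), Pd/C, EtOAc, rt
Reagents that add atoms: none
Why: Heterogeneous catalytic hydrogenation of the only C=C bond turns C1 and C2 into methylene groups, so no stereocentre arises, and ketals and ester are inert.

Step 10
Reactants: 18 methyl 8,8:13,13-bis(ethylenedioxy)-14,15,17,18-tetranorlabdan-19-oate
Product: 20 methyl 8,8:13,13-bis(ethylenedioxy)-14,15,17-trinorlabdan-19-oate (4S; C9 epimers), via lithium ester enolate 19 (not isolated)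
Conditions: LDA (lithium diisopropylamide), THF, −78 to 0 °C; then MeI, DMPU, −78 °C to rt
Reagents that add atoms: iodomethane CI
Why: Ester enolate alkylation, in which MeI should attack the exocyclic enolate on chair ring A from the equatorial α face because the axial C10 methyl blocks the β face, so the new methyl ends equatorial and the C19 ester axial (4S), the usual outcome for podocarpate-type enolates.

Step 11
Reactants: 20 methyl 8,8:13,13-bis(ethylenedioxy)-14,15,17-trinorlabdan-19-oate
Product: 21 methyl 8,13-dioxo-14,15,17-trinorlabdan-19-oate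
Conditions: 1 M HCl, THF, rt
Reagents that add atoms: water O
Why: Acid hydrolysis of both dioxolanes; the same acid enolises the C8 ketone toward C9 (more substituted enol), and axial protonation from the α face, away from the C10 methyl, should funnel both C9 epimers into the equatorial side chain with 9α-H, which is also the more stable epimer.

Step 12
Reactants: 21 methyl 8,13-dioxo-14,15,17-trinorlabdan-19-oate; 22 triethyl phosphonoacetate
Product: 23 15-ethyl 19-methyl (13E)-8-oxo-17-norlabd-13-ene-15,19-dioate
Conditions: NaH, 22, THF, 0 °C; then 21, 0 °C to rt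
Reagents that add atoms: none
Why: Horner–Wadsworth–Emmons olefination, in which the phosphonate anion should attack the unhindered C13 methyl ketone and not the C8 ketone flanked by C9 and quaternary C10; the E isomer (chain trans to the ester) should predominate and the minor Z isomer is removed by chromatography.

Step 13
Reactants: 23 15-ethyl 19-methyl (13E)-8-oxo-17-norlabd-13-ene-15,19-dioate
Product: 24 15-ethyl 19-methyl (13E)-labda-8(17),13-diene-15,19-dioate
Conditions: Ph3PCH3Br, KHMDS (KN(SiMe3)2), THF, 0 °C; then 23, 0 to 45 °C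
Reagents that add atoms: methyltriphenylphosphonium bromide C[P+](c1ccccc1)(c1ccccc1)c1ccccc1.[Br-]
Why: Wittig methylenation, established for 8-oxolabdanes, converts the C8 ketone into the C8(17) exocyclic alkene; the β,β-disubstituted enoate should resist ylide addition and C9 keeps the equatorial side chain.

Step 14
Reactants: 24 15-ethyl 19-methyl (13E)-labda-8(17),13-diene-15,19-dioate
Product: 25 methyl (13E)-15-hydroxylabda-8(17),13-dien-19-oate (methyl isocupressate)
Conditions: DIBAL-H (i-Bu2AlH), CH2Cl2, −78 °C; aq. potassium sodium tartrate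
Reagents that add atoms: none
Why: DIBAL-H 1,2-reduction of the conjugated ethyl ester; the C19 methyl ester is axial on quaternary C4 beside the C10 methyl and should stay untouched at −78 °C, and the E alkene geometry is retained.

Step 15
Reactants: 25 methyl (13E)-15-hydroxylabda-8(17),13-dien-19-oate; 26 hexadecanoyl chloride
Product: 27 methyl (13E)-15-(hexadecanoyloxy)labda-8(17),13-dien-19-oate (target)
Conditions: pyridine, DMAP (cat.), CH2Cl2, 0 °C to rt
Reagents that add atoms: none
Why: DMAP-catalysed O-acylation of the primary allylic alcohol, which affects no stereocentre and no alkene geometry.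

**Compound list**

1 | 2-methylcyclohex-2-en-1-one | CC1=CCCCC1=O | starting material
2 | (S)-2-methylcyclohex-2-en-1-ol | O[C@H]1CCCC=C1C | intermediate
3 | trimethyl orthoacetate (1,1,1-trimethoxyethane) | CC(OC)(OC)OC | starting material
4 | mixed orthoester, 1,1-dimethoxy-1-{[(1S)-2-methylcyclohex-2-en-1-yl]oxy}ethane | CC(OC)(OC)O[C@H]1CCCC=C1C | intermediate
5 | ketene acetal, 1-methoxy-1-{[(1S)-2-methylcyclohex-2-en-1-yl]oxy}ethene | C=C(OC)O[C@H]1CCCC=C1C | intermediate
6 | methyl 2-[(1S)-2-methylcyclohex-2-en-1-yl]acetate | COC(=O)C[C@@H]1CCCC=C1C | intermediate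
7 | methyl 2-[(1S)-2-methyl-4-oxocyclohex-2-en-1-yl]acetate | COC(=O)C[C@@H]1CCC(=O)C=C1C | intermediate
8 | methyl 2-[(1S,2S)-2-ethenyl-2-methyl-4-(trimethylsilyloxy)cyclohex-3-en-1-yl]acetate (vinyl trans to the acetate arm) | C[Si](C)(C)OC1=C[C@@](C)(C=C)[C@H](CC(=O)OC)CC1 | intermediate
9 | but-3-en-2-one (methyl vinyl ketone) | CC(=O)C=C | starting material
10 | methyl 2-[(1S,2S,3RS)-2-ethenyl-2-methyl-4-oxo-3-(3-oxobutyl)cyclohexyl]acetate (C9 epimers) | O=C1CC[C@@H](CC(=O)OC)[C@](C)(C=C)C1CCC(C)=O | intermediate
11 | methyl 2-[(6RS,7S,8S)-7-ethenyl-7-methyl-6-[2-(2-methyl-1,3-dioxolan-2-yl)ethyl]-1,4-dioxaspiro[4.5]decan-8-yl]acetate | O1CCOC12CC[C@@H](CC(=O)OC)[C@](C)(C=C)C2CCC2(C)OCCO2 | intermediate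
12 | ozonide (1,2,4-trioxolane) of 11 at the vinyl group | O1CCOC12CC[C@@H](CC(=O)OC)[C@](C)(C3OCOO3)C2CCC2(C)OCCO2 | intermediate
13 | methyl 2-[(6RS,7S,8S)-7-formyl-7-methyl-6-[2-(2-methyl-1,3-dioxolan-2-yl)ethyl]-1,4-dioxaspiro[4.5]decan-8-yl]acetate | O1CCOC12CC[C@@H](CC(=O)OC)[C@](C)(C=O)C2CCC2(C)OCCO2 | intermediate
14 | vinyltriphenylphosphonium bromide | C=C[P+](c1ccccc1)(c1ccccc1)c1ccccc1.[Br-] | starting material
15 | lithium ester enolate of 13 (C4=C19 enolate) | O1CCOC12CC[C@@H](C=C(OC)O[Li])[C@](C)(C=O)C2CCC2(C)OCCO2 | intermediate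
16 | phosphonium ylide, Michael adduct of 15 and 14 (C4–CH2–CH=PPh3) | O1CCOC12CC[C@@H](C(CC=P(c3ccccc3)(c3ccccc3)c3ccccc3)C(=O)OC)[C@](C)(C=O)C2CCC2(C)OCCO2 | intermediate
17 | methyl 8,8:13,13-bis(ethylenedioxy)-14,15,17,18-tetranorlabd-1-en-19-oate (trans-fused, 5α-H, 10β-methyl; C4/C9 epimers) | O1CCOC12CC[C@@H]3[C@](C)(C=CCC3C(=O)OC)C2CCC2(C)OCCO2 | intermediate
18 | methyl 8,8:13,13-bis(ethylenedioxy)-14,15,17,18-tetranorlabdan-19-oate (C4/C9 epimers) | O1CCOC12CC[C@@H]3[C@](C)(CCCC3C(=O)OC)C2CCC2(C)OCCO2 | intermediate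
19 | lithium ester enolate of 18 (C4=C19 enolate) | O1CCOC12CC[C@@H]3[C@](C)(CCCC3=C(OC)O[Li])C2CCC2(C)OCCO2 | intermediate
20 | methyl 8,8:13,13-bis(ethylenedioxy)-14,15,17-trinorlabdan-19-oate (4S: equatorial 4α-methyl, axial ester; C9 epimers) | O1CCOC12CC[C@@H]3[C@](C)(CCC[C@]3(C)C(=O)OC)C2CCC2(C)OCCO2 | intermediate
21 | methyl 8,13-dioxo-14,15,17-trinorlabdan-19-oate (9α-H) | O=C1CC[C@@H]2[C@](C)(CCC[C@]2(C)C(=O)OC)[C@H]1CCC(C)=O | intermediate
22 | triethyl phosphonoacetate | CCOC(=O)CP(=O)(OCC)OCC | starting material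
23 | 15-ethyl 19-methyl (13E)-8-oxo-17-norlabd-13-ene-15,19-dioate | O=C1CC[C@@H]2[C@](C)(CCC[C@]2(C)C(=O)OC)[C@H]1CC/C(C)=C/C(=O)OCC | intermediate
24 | 15-ethyl 19-methyl (13E)-labda-8(17),13-diene-15,19-dioate | C=C1CC[C@@H]2[C@](C)(CCC[C@]2(C)C(=O)OC)[C@H]1CC/C(C)=C/C(=O)OCC | intermediate
25 | methyl (13E)-15-hydroxylabda-8(17),13-dien-19-oate (methyl isocupressate) | C=C1CC[C@@H]2[C@](C)(CCC[C@]2(C)C(=O)OC)[C@H]1CC/C(C)=C/CO | intermediate
26 | hexadecanoyl chloride (palmitoyl chloride) | CCCCCCCCCCCCCCCC(=O)Cl | starting material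
27 | methyl (1S,4aR,5S,8aR)-5-[(3E)-5-(hexadecanoyloxy)-3-methylpent-3-en-1-yl]-1,4a-dimethyl-6-methylidenedecahydronaphthalene-1-carboxylate | C=C1CC[C@@H]2[C@](C)(CCC[C@]2(C)C(=O)OC)[C@H]1CC/C(C)=C/COC(=O)CCCCCCCCCCCCCCC | target

**Totals.** 15 steps; longest linear sequence 15 steps (from 1).

**Steps most likely to fail**

Step 8. The base may attack the aldehyde before it deprotonates the ester, or the ester enolate may be consumed by aldol addition to the aldehyde of a second molecule, so that the Michael–Wittig cascade does not start. The fallback sets out from 11 and makes the two ring A bonds in separate operations. Alkylation of the ester enolate of 11 (LDA, allyl bromide, THF, −78 °C) should give methyl 2-[(6RS,7S,8S)-7-ethenyl-7-methyl-6-[2-(2-methyl-1,3-dioxolan-2-yl)ethyl]-1,4-dioxaspiro[4.5]decan-8-yl]pent-4-enoate F1 (C3–C4 bond). Ring-closing metathesis of F1 with second-generation Grubbs catalyst, RuCl2(=CHPh)(H2IMes)(PCy3), in CH2Cl2 at 40 °C joins the C10 vinyl and the allyl group (C1=C2 bond) and comes back to the route at 17.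

Step 5. Bond formation at C9, next to quaternary C10, may be slower than protodesilylation of the enol ether, which would erase the regiochemical information. The fallback sets out from 8 and reverses the polarity of the C11–C12 bond. Mannich reaction of 8 with dimethylmethyleneammonium iodide (CH2Cl2, rt) should give methyl 2-[(1S,2S,3RS)-3-[(dimethylamino)methyl]-2-ethenyl-2-methyl-4-oxocyclohexyl]acetate F2. N-Methylation (MeI) gives trimethyl{[(2S,3S)-2-ethenyl-3-(2-methoxy-2-oxoethyl)-2-methyl-6-oxocyclohexyl]methyl}azanium iodide F3, and elimination with DBU gives methyl 2-[(1S,2S)-2-ethenyl-2-methyl-3-methylidene-4-oxocyclohexyl]acetate F4. Mukaiyama–Michael addition of 2-(trimethylsilyloxy)propene (TiCl4, CH2Cl2, −78 °C) to the unhindered exocyclic carbon of F4 comes back to the route at 10.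

Step 14. Hydride may also attack the C19 ester or add in conjugate fashion to the enoate. The fallback sets out from 24 and differentiates the two esters by hydrolysis. LiOH in THF–H2O should cleave only the unhindered ethyl ester and give (13E)-19-methoxy-19-oxolabda-8(17),13-dien-15-oic acid F5. Ethyl chloroformate and Et3N convert F5 into the ethyl carbonic mixed anhydride of (13E)-19-methoxy-19-oxolabda-8(17),13-dien-15-oic acid F6, which NaBH4 (THF–MeOH, 0 °C) reduces to the allylic alcohol, coming back to the route at 25.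

**Further compounds**

F1 | step 8 | methyl 2-[(6RS,7S,8S)-7-ethenyl-7-methyl-6-[2-(2-methyl-1,3-dioxolan-2-yl)ethyl]-1,4-dioxaspiro[4.5]decan-8-yl]pent-4-enoate | O1CCOC12CC[C@@H](C(CC=C)C(=O)OC)[C@](C)(C=C)C2CCC2(C)OCCO2
F2 | step 5 | methyl 2-[(1S,2S,3RS)-3-[(dimethylamino)methyl]-2-ethenyl-2-methyl-4-oxocyclohexyl]acetate | O=C1CC[C@@H](CC(=O)OC)[C@](C)(C=C)C1CN(C)C
F3 | step 5 | trimethyl{[(2S,3S)-2-ethenyl-3-(2-methoxy-2-oxoethyl)-2-methyl-6-oxocyclohexyl]methyl}azanium iodide | O=C1CC[C@@H](CC(=O)OC)[C@](C)(C=C)C1C[N+](C)(C)C.[I-]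
F4 | step 5 | methyl 2-[(1S,2S)-2-ethenyl-2-methyl-3-methylidene-4-oxocyclohexyl]acetate | O=C1CC[C@@H](CC(=O)OC)[C@](C)(C=C)C1=C
F5 | step 14 | (13E)-19-methoxy-19-oxolabda-8(17),13-dien-15-oic acid | C=C1CC[C@@H]2[C@](C)(CCC[C@]2(C)C(=O)OC)[C@H]1CC/C(C)=C/C(=O)O
F6 | step 14 | ethyl carbonic mixed anhydride of (13E)-19-methoxy-19-oxolabda-8(17),13-dien-15-oic acid | C=C1CC[C@@H]2[C@](C)(CCC[C@]2(C)C(=O)OC)[C@H]1CC/C(C)=C/C(=O)OC(=O)OCC
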